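Compound numbers used throughout: **1** quinone, **2** hydroquinone, **3** fluoroaldehyde, **4** mono-ether (in flask), **5** dialdehyde, **6** bis-formate (in flask), **7** bisphenol, **8** arm-tetrabromide (in flask), **9** octabromo dimethyl ether, **10** target.

## The problem

Compound **10** (C18H6Br8O6) is a centrosymmetric, linear triaryl bis-ether. Its central ring is a fully substituted benzene-1,2,4,5-tetrol in which one para pair of oxygens is free, the other para pair is arylated, and the two remaining carbons carry bromine; it is flanked by two identical 2,3,5-tribromo-4-hydroxyphenoxy rings. There is no stereocentre, and the diaryl ether axes are not expected to be configurationally stable, so only regiochemistry and chemoselectivity have to be controlled. Six of the eight bromines lie where electrophilic bromination goes unaided: the two positions ortho to each outer hydroxyl and the only two C–H positions of the central ring. The other two, one per outer ring, are meta to the hydroxyl and ortho to the ether oxygen, while the position related to them across the ether carbon keeps its hydrogen. No late bromination can tell these two sites apart or be made to stop after one. The sensitive part is the central hydroquinone, which air in base and bromine itself oxidise to a quinone whose aryloxy groups are vinylogous esters; the C–Br bonds exclude hydrogenolysis, halogen–metal exchange and late copper or palladium couplings. The enabling feature is the pattern on each outer ring: ether oxygen at C1, one bromine at C2, hydroxyl at C4. With formyl in place of hydroxyl this is 3-bromo-4-fluorobenzaldehyde (**3**), whose fluoride is activated towards a phenoxide and whose aldehyde can later be exchanged for OH by Baeyer–Villiger oxidation.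

## Retrosynthesis

**10 ⇒ 9 (two O–CH3 bonds).** The last cut removes only the methyl groups from the two central hydroxyls. They must stay until the end because base, peracid and bromine would each turn a free central hydroquinone into the quinone. Methyl is preferred to benzyl or an acetal because it survives K2CO3 at 80 °C, peracid and the HBr released during bromination, and because the purchasable quinone **1** already carries it. The forward step must cleave two flanked aryl methyl ethers without touching diaryl ethers or C–Br bonds, which is the profile of BBr3.

**9 ⇒ 7 (six C–Br bonds).** Removing the four bromines ortho to the outer hydroxyls and the two on the central ring leads to bisphenol **7**, which keeps only the two bromines that cannot be introduced late. Carrying the six through the ether formation instead was rejected: a brominated core phenoxide is flanked on both sides and weakly nucleophilic, and more bromine on the electrophile adds further displaceable halides. The forward reaction must deliver exactly six bromines. It is helped because the six sites are the most electron-rich C–H positions of **7**, whereas the seventh candidate (the outer-ring C–H next to the ether oxygen) is meta to OH on a ring that by then bears three bromines.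

**7 ⇒ 5 (two aryl C–OH bonds, traced back to aryl C–CHO).** A hydroxyl para to the leaving group would shut down nucleophilic aromatic substitution; an aldehyde switches it on. The aryloxy group para to the aldehyde in **5** in turn favours aryl migration in the Baeyer–Villiger step. A nitro group would activate more strongly but needs three operations to become OH, the aldehyde one.

**5 ⇒ 2 + two 3 (the two outer-ring C–O bonds).** Each ether is cut on the side of the outer ring. Cutting on the central-ring side would need an electrophilic tetraoxygenated arene, meaning copper-mediated coupling of an electron-rich dihalide with a hindered, electron-poor bromophenol. The chosen cut gives two simple fragments, halves the problem by symmetry and is a plain addition–elimination. It asks that fluoride, not bromide, be displaced and that both phenoxide oxygens react.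

**2 ⇒ 1 (redox adjustment).** Hydroquinone **2** is too air-sensitive to store and is made when needed from the stable quinone **1**.

## Roads not taken

**Alternative 1:** Here the outer rings are built rather than bought. Each is cut along two C–C bonds into a 2-(aryloxy)malonaldehyde unit and a five-carbon ketodiester. The two malonaldehyde units sit on the pre-brominated, methylated core in 2,2'-[(2,5-dibromo-3,6-dimethoxy-1,4-phenylene)bis(oxy)]dimalonaldehyde A2; the ketodiester is dimethyl 3-oxopentanedioate A3. Knoevenagel condensation followed by intramolecular aldol condensation would close both rings and give tetramethyl 5,5'-[(2,5-dibromo-3,6-dimethoxy-1,4-phenylene)bis(oxy)]bis(2-hydroxyisophthalate) A1.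
- Merits: the ester groups mark both positions ortho to each new hydroxyl, so saponification and bromodecarboxylation would place bromine there without relying on directing effects. The core bromines are present from the start, so the core has no oxidisable C–H.
- Weak points: A1 has two equivalent C–H positions ortho to the ether oxygen and the target needs exactly one of them brominated. That is the hard part of the problem, left unsolved and postponed to an electron-poor ring. A2 is a fourfold, enolised and self-condensing aldehyde that must be made by O-alkylation of a doubly flanked, weakly nucleophilic hydroquinone. Four condensations must succeed in one molecule, and the route is several steps longer.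
- Comparison: this road does place the four ortho-to-hydroxyl bromines by construction, which the chosen plan leaves to inherent reactivity. The chosen plan can afford that because those are the sites bromine prefers anyway, and it fixes by construction the one bromine per arm that Alternative 1 cannot.

**Alternative 2:** All eight C–Br bonds are cut at once, back to 2,5-bis(4-hydroxyphenoxy)benzene-1,4-diol A5. Excess bromine would brominate arms and core, oxidise the central hydroquinone in passing and end at 2,5-dibromo-3,6-bis(2,3,5-tribromo-4-hydroxyphenoxy)-1,4-benzoquinone A4, which Na2S2O4 would reduce to **10**.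
- Merits: it is the shortest road by a clear margin, uses no protecting groups and follows a plausible biogenetic logic. The oxidation to the quinone becomes part of the plan instead of a hazard.
- Weak points: the first two bromines on each arm go ortho to the hydroxyl easily, but the third must enter meta to OH, next to the ether oxygen, at one of two equivalent positions of an already dibrominated ring, and then stop. Conditions forcing enough for that site will not separate tri- from tetrabromo arms, and the resulting mixture of closely related polybromides would be very hard to resolve. The quinone core holds its aryloxy groups as vinylogous esters towards HBr and water.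
- Comparison: in step count and atom economy this road is better than the chosen one. The chosen plan sets against it that no bromine position depends on discrimination between equivalent sites: the two awkward bromines arrive with **3**, the other six go to the most reactive positions of **7**, and the core is shielded from oxidation until the last step.

**Alternative 3:** The cut lies inside the central ring. One C–C bond of 2,5-bis(4-methoxyphenoxy)-1,4-benzoquinone A6 is opened, leading back to 4-hydroxy-3-(4-methoxyphenoxy)-4-[(4-methoxyphenoxy)ethynyl]cyclobut-2-en-1-one A7. Heating A7 would open the four-membered ring and reclose it as a six-membered one through C–C bond formation between the former carbonyl carbon and the aryloxy-bearing alkyne carbon (Moore rearrangement).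
- Merits: the ring expansion is dependable and regiospecific for the 2,5-pattern, it is convergent, and it delivers the core at the robust quinone level.
- Weak points: the key step is spent on the one ring that can be bought with the right oxygenation (**1**). A7 needs a metallated aryloxyalkyne and a cyclobutenedione partner with a vinylic hydrogen, both several steps from commercial material and sensitive. A6 has unbrominated 4-methoxyphenoxy arms, so the whole bromination problem of Alternative 2 is still ahead, followed by demethylation and reduction. The count is roughly twice that of the chosen route.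
- Comparison: its one real advantage is that no air-sensitive hydroquinone dianion is handled. The chosen plan answers this by generating **2** immediately before use under argon.

Key step: step 2

## Route

Step 1
Reactants: 1 2,5-dimethoxy-1,4-benzoquinone
Product: 2 2,5-dimethoxybenzene-1,4-diol
Conditions: Na2S2O4 (3 equiv), THF/H2O, rt, Ar; EtOAc extraction under Ar, crude used at once
Reagents that add atoms: none
Why: Dithionite reduction of a p-benzoquinone to its hydroquinone is a standard, fast two-electron reduction that leaves the methoxy groups untouched; because the electron-rich product reoxidises in air it is dried and concentrated under argon and taken straight into step 2.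

Step 2
Reactants: 2 2,5-dimethoxybenzene-1,4-diol; 3 3-bromo-4-fluorobenzaldehyde (2.3 equiv)
Product: 5 4,4'-[(2,5-dimethoxy-1,4-phenylene)bis(oxy)]bis(3-bromobenzaldehyde), via mono-ether phenol 4 (not isolated)
Conditions: K2CO3 (4 equiv), degassed DMF, 80 °C, Ar
Reagents that add atoms: none
Why: K2CO3 deprotonates 2, and each phenoxide oxygen adds to C4 of 3, the fluorine-bearing carbon para to the formyl group, giving a Meisenheimer anion whose charge is delocalised into the aldehyde; loss of fluoride restores aromaticity (addition–elimination, SNAr). The first substitution gives the phenoxide of 4, still electron-rich through its methoxy donors, which repeats the sequence. The closest known reaction type is the twofold K2CO3/DMF etherification of hydroquinones with 4-fluorobenzaldehydes to 1,4-bis(4-formylphenoxy)benzenes. No ring is closed and no stereocentre is formed. The selectivity needed is fluoride over bromide: addition is rate-limiting, so the strongly polarised C–F carbon para to the acceptor reacts, whereas the C–Br carbon is meta to the aldehyde and cannot stabilise an adduct. O- rather than C-arylation follows from the hard phenoxide in a dipolar aprotic solvent, complete double substitution from the excess of 3, and survival of the dianion from rigorous exclusion of oxygen.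

Step 3
Reactants: 5 4,4'-[(2,5-dimethoxy-1,4-phenylene)bis(oxy)]bis(3-bromobenzaldehyde)
Product: 7 4,4'-[(2,5-dimethoxy-1,4-phenylene)bis(oxy)]bis(3-bromophenol), via bis-formate ester 6 (not isolated)
Conditions: mCPBA (3 equiv), KH2PO4, CH2Cl2, 0 °C to rt; then HCl (cat.), MeOH, rt
Reagents that add atoms: mCPBA (3-chloroperoxybenzoic acid), O=C(OO)c1cccc(Cl)c1
Why: Baeyer–Villiger (Dakin-type) oxidation: in the Criegee adduct the aryl group, made electron-rich by the para aryloxy substituent, migrates in preference to hydride to give the aryl formate, which acid-catalysed methanolysis cleaves to the phenol. The phosphate buffer suppresses acid-promoted side reactions of the electron-rich central ring; aryl bromides and ethers are inert to the peracid.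

Step 4
Reactants: 7 4,4'-[(2,5-dimethoxy-1,4-phenylene)bis(oxy)]bis(3-bromophenol)
Product: 9 4,4'-[(2,5-dibromo-3,6-dimethoxy-1,4-phenylene)bis(oxy)]bis(2,3,6-tribromophenol), via arm-tetrabrominated bisphenol 8 (not isolated)
Conditions: Br2 (6.2 equiv), AcOH/CH2Cl2, 0 °C to rt, dark; aq. Na2S2O3
Reagents that add atoms: bromine, BrBr
Why: Electrophilic aromatic bromination at the six most activated C–H positions: the two sites ortho to each free phenol are expected to react first, then the two core sites, each ortho to a methoxy and an aryloxy oxygen; whichever order is taken the same hexabromination product results. The only remaining C–H on each arm is meta to OH on a ring bearing three bromines, so dosing the bromine should stop the reaction there, and the methyl ethers keep the core from being oxidised to the quinone.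

Step 5
Reactants: 9 4,4'-[(2,5-dibromo-3,6-dimethoxy-1,4-phenylene)bis(oxy)]bis(2,3,6-tribromophenol)
Product: 10 2,5-dibromo-3,6-bis(2,3,5-tribromo-4-hydroxyphenoxy)benzene-1,4-diol
Conditions: BBr3 (6 equiv), CH2Cl2, −78 °C to rt, Ar; H2O at 0 °C, aq. Na2S2O4 wash
Reagents that add atoms: none
Why: BBr3 demethylation of aryl methyl ethers: boron coordinates the methoxy oxygen and bromide removes the methyl group by SN2, with the phenol released on aqueous work-up; diaryl ethers and aryl bromides are inert. The two methoxy groups are twisted out of conjugation by their flanking substituents and should cleave readily, and the reductive wash keeps the product at the hydroquinone level.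

## Compound list

1 | 2,5-dimethoxy-1,4-benzoquinone | COC1=CC(=O)C(OC)=CC1=O | starting material
2 | 2,5-dimethoxybenzene-1,4-diol | COc1cc(O)c(OC)cc1O | intermediate
3 | 3-bromo-4-fluorobenzaldehyde | O=Cc1ccc(F)c(Br)c1 | starting material
4 | 3-bromo-4-(4-hydroxy-2,5-dimethoxyphenoxy)benzaldehyde | COc1cc(Oc2ccc(C=O)cc2Br)c(OC)cc1O | intermediate
5 | 4,4'-[(2,5-dimethoxy-1,4-phenylene)bis(oxy)]bis(3-bromobenzaldehyde) | COc1cc(Oc2ccc(C=O)cc2Br)c(OC)cc1Oc1ccc(C=O)cc1Br | intermediate
6 | [(2,5-dimethoxy-1,4-phenylene)bis(oxy)]bis(3-bromo-4,1-phenylene) diformate | COc1cc(Oc2ccc(OC=O)cc2Br)c(OC)cc1Oc1ccc(OC=O)cc1Br | intermediate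
7 | 4,4'-[(2,5-dimethoxy-1,4-phenylene)bis(oxy)]bis(3-bromophenol) | COc1cc(Oc2ccc(O)cc2Br)c(OC)cc1Oc1ccc(O)cc1Br | intermediate
8 | 4,4'-[(2,5-dimethoxy-1,4-phenylene)bis(oxy)]bis(2,3,6-tribromophenol) | COc1cc(Oc2cc(Br)c(O)c(Br)c2Br)c(OC)cc1Oc1cc(Br)c(O)c(Br)c1Br | intermediate
9 | 4,4'-[(2,5-dibromo-3,6-dimethoxy-1,4-phenylene)bis(oxy)]bis(2,3,6-tribromophenol) | COc1c(Br)c(Oc2cc(Br)c(O)c(Br)c2Br)c(OC)c(Br)c1Oc1cc(Br)c(O)c(Br)c1Br | intermediate
10 | 2,5-dibromo-3,6-bis(2,3,5-tribromo-4-hydroxyphenoxy)benzene-1,4-diol | Oc1c(Br)c(Oc2cc(Br)c(O)c(Br)c2Br)c(O)c(Br)c1Oc1cc(Br)c(O)c(Br)c1Br | target

## Step count and least certain steps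

Total step count: 5. Longest linear sequence: 5 steps (1 → 2 → 5 → 7 → 9 → 10); 3 enters at step 2.

**Step 2 (key step).** The most likely failure is reoxidation of the dianion of 2 by traces of oxygen during isolation and transfer, which removes the nucleophile and produces semiquinone-derived tar. Stalling at the mono-ether stage and consumption of 3 by dimethylamine from DMF are secondary risks. The fallback sets out from 1 and never isolates the hydroquinone. Reductive acetylation of 1 (Zn, Ac2O, NaOAc) gives the air-stable, storable 2,5-dimethoxy-1,4-phenylene diacetate F1. This is deacetylated in the reaction flask with K2CO3 in degassed MeOH, the volatiles are removed under argon, and DMF and 3 are added to the residual potassium phenoxide. The sequence comes back to the route at 5.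

**Step 3.** Two processes threaten this step: hydride instead of aryl migration, leading to carboxylic acids, and electrophilic oxidation of the tetraoxygenated central ring by the peracid. The fallback avoids peroxides and sets out from 2. Substitution with purchased 2-bromo-1-fluoro-4-nitrobenzene F2 (K2CO3, DMF) gives 1,4-bis(2-bromo-4-nitrophenoxy)-2,5-dimethoxybenzene F3. Reduction with Fe powder and NH4Cl in EtOH/H2O, which spares the aryl bromides, gives 4,4'-[(2,5-dimethoxy-1,4-phenylene)bis(oxy)]bis(3-bromoaniline) F4. Diazotisation (NaNO2, aq. H2SO4, 0 °C) gives 4,4'-[(2,5-dimethoxy-1,4-phenylene)bis(oxy)]bis(3-bromobenzenediazonium) bis(hydrogensulfate) F5, and hydroxydediazoniation with Cu2O and Cu(NO3)2 in water at rt returns to the route at 7.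

**Step 4.** The risks are uneven bromination (incomplete reaction at the crowded sites alongside over-bromination at the remaining arm C–H) and, if water is present, ipso attack para to the arm hydroxyl with loss of the core. The fallback stages the halogenation and sets out from 5, whose arms are deactivated by the formyl groups. Br2 (2 equiv, CH2Cl2/AcOH, 0 °C) brominates only the core to give 4,4'-[(2,5-dibromo-3,6-dimethoxy-1,4-phenylene)bis(oxy)]bis(3-bromobenzaldehyde) F6. Baeyer–Villiger oxidation with mCPBA gives [(2,5-dibromo-3,6-dimethoxy-1,4-phenylene)bis(oxy)]bis(3-bromo-4,1-phenylene) diformate F7, and methanolysis gives 4,4'-[(2,5-dibromo-3,6-dimethoxy-1,4-phenylene)bis(oxy)]bis(3-bromophenol) F8. Br2 (4 equiv, AcOH) then has only the four positions ortho to the arm hydroxyls left, and the sequence rejoins the route at 9.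

**Step 5.** Partial aerial oxidation of the product hydroquinone during work-up and purification, giving hydroquinone/quinone mixtures, is the main concern; incomplete cleavage of the flanked methyl ethers is the second. The fallback sets out from 9 and purifies at the quinone level. After the BBr3 treatment the crude material is oxidised deliberately with aqueous FeCl3 in EtOAc to 2,5-dibromo-3,6-bis(2,3,5-tribromo-4-hydroxyphenoxy)-1,4-benzoquinone F9. This is purified as the air-stable quinone and reduced with aqueous Na2S2O4 immediately before isolation, returning to the route at 10.

## Further compounds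

F1 | step 2 | 2,5-dimethoxy-1,4-phenylene diacetate | COc1cc(OC(C)=O)c(OC)cc1OC(C)=O
F2 | step 3 | 2-bromo-1-fluoro-4-nitrobenzene | O=[N+]([O-])c1ccc(F)c(Br)c1
F3 | step 3 | 1,4-bis(2-bromo-4-nitrophenoxy)-2,5-dimethoxybenzene | COc1cc(Oc2ccc([N+](=O)[O-])cc2Br)c(OC)cc1Oc1ccc([N+](=O)[O-])cc1Br
F4 | step 3 | 4,4'-[(2,5-dimethoxy-1,4-phenylene)bis(oxy)]bis(3-bromoaniline) | COc1cc(Oc2ccc(N)cc2Br)c(OC)cc1Oc1ccc(N)cc1Br
F5 | step 3 | 4,4'-[(2,5-dimethoxy-1,4-phenylene)bis(oxy)]bis(3-bromobenzenediazonium) bis(hydrogensulfate) | COc1cc(Oc2ccc([N+]#N)cc2Br)c(OC)cc1Oc1ccc([N+]#N)cc1Br.OS(=O)(=O)[O-].OS(=O)(=O)[O-]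
F6 | step 4 | 4,4'-[(2,5-dibromo-3,6-dimethoxy-1,4-phenylene)bis(oxy)]bis(3-bromobenzaldehyde) | COc1c(Br)c(Oc2ccc(C=O)cc2Br)c(OC)c(Br)c1Oc1ccc(C=O)cc1Br
F7 | step 4 | [(2,5-dibromo-3,6-dimethoxy-1,4-phenylene)bis(oxy)]bis(3-bromo-4,1-phenylene) diformate | COc1c(Br)c(Oc2ccc(OC=O)cc2Br)c(OC)c(Br)c1Oc1ccc(OC=O)cc1Br
F8 | step 4 | 4,4'-[(2,5-dibromo-3,6-dimethoxy-1,4-phenylene)bis(oxy)]bis(3-bromophenol) | COc1c(Br)c(Oc2ccc(O)cc2Br)c(OC)c(Br)c1Oc1ccc(O)cc1Br
F9 | step 5 | 2,5-dibromo-3,6-bis(2,3,5-tribromo-4-hydroxyphenoxy)-1,4-benzoquinone | O=C1C(Br)=C(Oc2cc(Br)c(O)c(Br)c2Br)C(=O)C(Br)=C1Oc1cc(Br)c(O)c(Br)c1Br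
A1 | alternative 1 | tetramethyl 5,5'-[(2,5-dibromo-3,6-dimethoxy-1,4-phenylene)bis(oxy)]bis(2-hydroxyisophthalate) | COC(=O)c1cc(Oc2c(Br)c(OC)c(Oc3cc(C(=O)OC)c(O)c(C(=O)OC)c3)c(Br)c2OC)cc(C(=O)OC)c1O
A2 | alternative 1 | 2,2'-[(2,5-dibromo-3,6-dimethoxy-1,4-phenylene)bis(oxy)]dimalonaldehyde | COc1c(Br)c(OC(C=O)C=O)c(OC)c(Br)c1OC(C=O)C=O
A3 | alternative 1 | dimethyl 3-oxopentanedioate | COC(=O)CC(=O)CC(=O)OC
A4 | alternative 2 | 2,5-dibromo-3,6-bis(2,3,5-tribromo-4-hydroxyphenoxy)-1,4-benzoquinone | O=C1C(Br)=C(Oc2cc(Br)c(O)c(Br)c2Br)C(=O)C(Br)=C1Oc1cc(Br)c(O)c(Br)c1Br
A5 | alternative 2 | 2,5-bis(4-hydroxyphenoxy)benzene-1,4-diol | Oc1ccc(Oc2cc(O)c(Oc3ccc(O)cc3)cc2O)cc1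
A6 | alternative 3 | 2,5-bis(4-methoxyphenoxy)-1,4-benzoquinone | COc1ccc(OC2=CC(=O)C(Oc3ccc(OC)cc3)=CC2=O)cc1
A7 | alternative 3 | 4-hydroxy-3-(4-methoxyphenoxy)-4-[(4-methoxyphenoxy)ethynyl]cyclobut-2-en-1-one | COc1ccc(OC#CC2(O)C(Oc3ccc(OC)cc3)=CC2=O)cc1
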